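**Remark 1:** Stevensine has no stereocentre and its only non-aromatic C=C bond is endocyclic, so there is no configuration to set; the route gives the achiral compound exactly as drawn.
**Remark 2:** 4-Bromo-7-chloro-1H-indole (1) and imidazo[1,2-a]pyrimidine (3) are taken as catalogue compounds.

## Retrosynthetic overview

1. Stevensine ⇐ hydrazinolysis of a 3-substituted imidazo[1,2-a]pyrimidine (masked 2-aminoimidazole), after dibromination of the pyrrole at C2/C3 of the bicyclic lactam.
2. Key disconnection: the lactam nitrogen N7 is taken out from between C6 and C8. The azepinone ring (C3a–C4–C5–C6–N7–C8–C8a) contracts to the benzene ring of a 4-heteroaryl-7-azidoindole (C8 = indole C7, C6 = indole C6). Forward, photolysis of the azide in methoxide inserts N into the C6–C7 bond and gives the C8 lactim ether with C4=C5 and C6H2 already in place.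
3. Azide ⇐ aryl amine ⇐ aryl chloride (C7–N by Pd amination); the C4–C3' biaryl bond ⇐ direct C–H arylation of imidazo[1,2-a]pyrimidine with 4-bromo-7-chloroindole.
4. Ring order: indole (bought) → imidazopyrimidine attached → benzene ring expanded to the azepine → pyrimidine ring cut away to reveal the aminoimidazole.

Key step: step 5

## Route

Step 1
Reactants: 1 4-bromo-7-chloro-1H-indole
Product: 2 4-bromo-7-chloro-1-(p-toluenesulfonyl)-1H-indole
Conditions: NaH, TsCl, DMF, 0 °C → rt
Reagents that add atoms: p-toluenesulfonyl chloride, Cc1ccc(cc1)S(=O)(=O)Cl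
Why: N-Sulfonylation of the sodium indolide is routine, and the tosyl group removes the N1–H that lies next to C7 (no N–H transfer to the later nitrene, no indolide formation in methoxide) and leaves by methanolysis in the pot of step 5.

Step 2
Reactants: 2 4-bromo-7-chloro-1-(p-toluenesulfonyl)-1H-indole; 3 imidazo[1,2-a]pyrimidine
Product: 4 3-[7-chloro-1-(p-toluenesulfonyl)-1H-indol-4-yl]imidazo[1,2-a]pyrimidine
Conditions: Pd(OAc)2 (cat.), PPh3, Cs2CO3, 1,4-dioxane, 100 °C
Reagents that add atoms: none
Why: Pd-catalysed direct C–H arylation (concerted metalation–deprotonation) of imidazo[1,2-a]pyrimidine is selective for C3, its most electron-rich position, and Pd/PPh3 inserts into the C4–Br bond but not into the C7–Cl bond.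

Step 3
Reactants: 4 3-[7-chloro-1-(p-toluenesulfonyl)-1H-indol-4-yl]imidazo[1,2-a]pyrimidine
Product: 6 4-(imidazo[1,2-a]pyrimidin-3-yl)-1-(p-toluenesulfonyl)-1H-indol-7-amine, via N-(diphenylmethylene)-4-(imidazo[1,2-a]pyrimidin-3-yl)-1-(p-toluenesulfonyl)-1H-indol-7-amine 5 (not isolated)
Conditions: Ph2C=NH, Pd2(dba)3 (cat.), XPhos, Cs2CO3, toluene, 100 °C; then 2 M aq. HCl, THF, rt
Reagents that add atoms: benzophenone imine, N=C(c1ccccc1)c1ccccc1
Why: Buchwald–Hartwig amination of the aryl chloride with benzophenone imine as ammonia surrogate runs with a carbonate base that spares the N-tosyl group, and the N-aryl ketimine is hydrolysed by dilute acid at room temperature.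

Step 4
Reactants: 6 4-(imidazo[1,2-a]pyrimidin-3-yl)-1-(p-toluenesulfonyl)-1H-indol-7-amine
Product: 7 3-[7-azido-1-(p-toluenesulfonyl)-1H-indol-4-yl]imidazo[1,2-a]pyrimidine
Conditions: t-BuONO, TMSN3, MeCN, 0 °C → rt, in the dark
Reagents that add atoms: tert-butyl nitrite, CC(C)(C)ON=O; azidotrimethylsilane, C[Si](C)(C)N=[N+]=[N-]
Why: Non-aqueous diazotisation with azide capture (Sandmeyer-type azidation via the aryl pentazene) converts ArNH2 into ArN3, and with N1 sulfonylated the diazonium ion cannot close onto the ring nitrogen to a fused triazole.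

Step 5
Reactants: 7 3-[7-azido-1-(p-toluenesulfonyl)-1H-indol-4-yl]imidazo[1,2-a]pyrimidine
Product: 10 4-(imidazo[1,2-a]pyrimidin-3-yl)-8-methoxy-1,6-dihydropyrrolo[2,3-c]azepine, via fused 2H-azirine (N bridging former indole C6 and C7, C7=N) 8 (not isolated), via 4-(imidazo[1,2-a]pyrimidin-3-yl)-8-methoxy-1-(p-toluenesulfonyl)-1,6-dihydropyrrolo[2,3-c]azepine 9 (not isolated)
Conditions: hν (365 nm), NaOMe (0.5 M, anhydrous), MeOH–1,4-dioxane 1:1, degassed, c ≈ 5 mM, 15 °C, short irradiation (flow); then 50 °C; NH4Cl work-up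
Reagents that add atoms: sodium methoxide, [Na+].[O-]C
Why: Irradiation expels N2 to give the singlet 7-indolylnitrene, which adds to the only ortho CH (C6) to form azirine 8; methoxide adds to the strained C7=N bond and the azanorcaradiene-type aziridinide opens its C6–C7 bond, so nitrogen is inserted between C7 and C6 and the benzene ring becomes the azepine (a 6→7 ring expansion through a three-membered ring that forms by nitrene addition to the C6=C7 π bond and opens electrocyclically, not a closure from an open chain). The closest known reaction type is the photolytic ring expansion of bicyclic (het)aryl azides that carry the azide next to the ring fusion (azidonaphthalenes, azidoquinolines) in methanolic methoxide to fused methoxy-azepines and -diazepines, which likewise end with a CH2 next to the new ring nitrogen. Protonation of the delocalised C4–C5–C6 anion at C6 restores the pyrrole sextet and leaves C4=C5 conjugated with the pyrrole and the heteroaryl group, which is exactly the unsaturation of stevensine, and methoxide equilibration should favour this tautomer over the C5=C6 isomer. The step needs insertion into C6–C7 and not C7–C7a (C7a is quaternary and part of the pyrrole), ring expansion rather than rearomatising C–N cleavage to amino-anisole-type products (secured by the strongly basic, N-deprotonating methoxide medium) and singlet rather than triplet chemistry (direct irradiation near room temperature, dilute, degassed, no sensitiser). The N-tosyl group blocks hydrogen transfer from N1 to the nitrene, and once the pyrrole carries the electron-withdrawing imidate it is cleaved by the same methoxide on warming, while anhydrous conditions keep the imidazo[1,2-a]pyrimidine from Dimroth-type ring opening. No stereocentre is formed, since C6 is sp3 with one hydrogen only in transient 8.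

Step 6
Reactants: 10 4-(imidazo[1,2-a]pyrimidin-3-yl)-8-methoxy-1,6-dihydropyrrolo[2,3-c]azepine
Product: 12 2,3-dibromo-4-(imidazo[1,2-a]pyrimidin-3-yl)-6,7-dihydropyrrolo[2,3-c]azepin-8(1H)-one, via 4-(imidazo[1,2-a]pyrimidin-3-yl)-6,7-dihydropyrrolo[2,3-c]azepin-8(1H)-one 11 (not isolated)
Conditions: HBr (33% in AcOH), 45 °C; then Br2 (2.05 equiv), AcOH, 10 °C → rt; aq. Na2S2O3/NaHCO3 work-up
Reagents that add atoms: bromine, BrBr
Why: Bromide demethylates the protonated lactim ether by SN2 at the O-methyl carbon (Pinner-salt dealkylation, which avoids the ring opening to an amino ester that aqueous acid hydrolysis of a lactim ether would give), and the 2-acylpyrrole so formed undergoes electrophilic aromatic bromination at its two free positions while the protonated heteroaryl group on C4 deactivates the C4=C5 bond.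

Step 7
Reactants: 12 2,3-dibromo-4-(imidazo[1,2-a]pyrimidin-3-yl)-6,7-dihydropyrrolo[2,3-c]azepin-8(1H)-one
Product: 13 stevensine
Conditions: N2H4·H2O (excess), EtOH, 90 °C, sealed tube, under N2
Reagents that add atoms: none
Why: Hydrazine adds to the pyrimidine ring of the imidazo[1,2-a]pyrimidine, and ring opening and recyclisation expel C5–C7 as pyrazole and leave N8 as the exocyclic NH2 of the 2-aminoimidazole, a known unmasking that secondary lactams and bromopyrrole carboxamides tolerate.

## Compound list

1 | 4-bromo-7-chloro-1H-indole | Clc1ccc(Br)c2cc[nH]c12 | starting material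
2 | 4-bromo-7-chloro-1-(p-toluenesulfonyl)-1H-indole | Cc1ccc(cc1)S(=O)(=O)n1ccc2c(Br)ccc(Cl)c12 | intermediate
3 | imidazo[1,2-a]pyrimidine | c1cnc2nccn2c1 | starting material
4 | 3-[7-chloro-1-(p-toluenesulfonyl)-1H-indol-4-yl]imidazo[1,2-a]pyrimidine | Cc1ccc(cc1)S(=O)(=O)n1ccc2c(-c3cnc4ncccn34)ccc(Cl)c12 | intermediate
5 | N-(diphenylmethylene)-4-(imidazo[1,2-a]pyrimidin-3-yl)-1-(p-toluenesulfonyl)-1H-indol-7-amine | Cc1ccc(cc1)S(=O)(=O)n1ccc2c(-c3cnc4ncccn34)ccc(N=C(c3ccccc3)c3ccccc3)c12 | intermediate
6 | 4-(imidazo[1,2-a]pyrimidin-3-yl)-1-(p-toluenesulfonyl)-1H-indol-7-amine | Cc1ccc(cc1)S(=O)(=O)n1ccc2c(-c3cnc4ncccn34)ccc(N)c12 | intermediate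
7 | 3-[7-azido-1-(p-toluenesulfonyl)-1H-indol-4-yl]imidazo[1,2-a]pyrimidine | Cc1ccc(cc1)S(=O)(=O)n1ccc2c(-c3cnc4ncccn34)ccc(N=[N+]=[N-])c12 | intermediate
8 | fused 2H-azirine from 7 (N bridging former indole C6 and C7, C7=N; C6 racemic, transient) | Cc1ccc(cc1)S(=O)(=O)n1ccc2c1C1=NC1C=C2c1cnc2ncccn12 | intermediate
9 | 4-(imidazo[1,2-a]pyrimidin-3-yl)-8-methoxy-1-(p-toluenesulfonyl)-1,6-dihydropyrrolo[2,3-c]azepine | COC1=NCC=C(c2cnc3ncccn23)c2ccn(S(=O)(=O)c3ccc(C)cc3)c12 | intermediate
10 | 4-(imidazo[1,2-a]pyrimidin-3-yl)-8-methoxy-1,6-dihydropyrrolo[2,3-c]azepine | COC1=NCC=C(c2cnc3ncccn23)c2cc[nH]c12 | intermediate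
11 | 4-(imidazo[1,2-a]pyrimidin-3-yl)-6,7-dihydropyrrolo[2,3-c]azepin-8(1H)-one | O=C1NCC=C(c2cnc3ncccn23)c2cc[nH]c12 | intermediate
12 | 2,3-dibromo-4-(imidazo[1,2-a]pyrimidin-3-yl)-6,7-dihydropyrrolo[2,3-c]azepin-8(1H)-one | O=C1NCC=C(c2cnc3ncccn23)c2c(Br)c(Br)[nH]c12 | intermediate
13 | stevensine | Nc1ncc(C2=CCNC(=O)c3[nH]c(Br)c(Br)c32)[nH]1 | target

## Step count and risks

Total step count: 7. Longest linear sequence: 7 steps (1 → 13).

**Step 5 (key step).** The singlet nitrene may relax to the triplet (reduction to the amine, azo coupling), the methoxide adduct may open with rearomatisation instead of ring expansion, or the tosyl group may be lost before irradiation is complete. The fallback sets out from 3 and comes back at 11, building the azepinone by alkyne hydroarylation instead of nitrogen insertion. 3 is iodinated at C3 (NIS, MeCN) to 3-iodoimidazo[1,2-a]pyrimidine F1. Reductive amination of 2,4-dimethoxybenzaldehyde with propargylamine (NaBH4, MeOH) gives N-(2,4-dimethoxybenzyl)prop-2-yn-1-amine F2, which is acylated with 2-(trichloroacetyl)pyrrole (Et3N, MeCN, 60 °C) to N-(2,4-dimethoxybenzyl)-N-(prop-2-yn-1-yl)-1H-pyrrole-2-carboxamide F3. Sonogashira coupling of F1 with F3 (Pd(PPh3)2Cl2, CuI, Et3N, DMF) gives the heteroaryl alkyne F4. Cationic gold(I) (JohnPhosAu(MeCN)SbF6, one equivalent of MsOH to protonate the heterocycle, DCE, 60 °C) should effect 7-endo-dig hydroarylation from pyrrole C3 onto the alkyne carbon bearing the heteroaryl group, the known mode for aryl-substituted N-propargyl indole- and pyrrole-2-carboxamides, to give the N7-(2,4-dimethoxybenzyl) lactam F5. TFA/anisole removes the benzyl group to give 11, which enters the bromination stage of step 6.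

**Step 6.** Bromine may attack the electron-rich C4=C5 bond at C5, or overbrominate, in competition with the second pyrrole bromination. The fallback sets out from 10 and comes back at 13, brominating a substrate that has no alkene. 10 is demethylated with HBr/AcOH as in step 6 and lactam 11 is isolated. Ionic hydrogenation (Et3SiH, TFA, 50 °C; protonation at C5, hydride capture of the pyrrole-stabilised C4 cation) gives the racemic tetrahydro lactam F6. NBS (2 equiv, THF, 0 °C) gives its 2,3-dibromide F7, and hydrazinolysis as in step 7 gives (±)-hymenin F8. Bromination of the aminoimidazole at C5' (Br2, TFA) gives (±)-5'-bromohymenin F9. Heating F9 in MeSO3H should eliminate HBr through the exocyclic azafulvene-type tautomer, install C4=C5 and give 13, which erases the C4 stereocentre of F6–F9.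

**Step 3.** Oxidative addition into the hindered C7–Cl bond next to the N-tosyl group may be slow, the basic heterocycle may sequester palladium, or hydrodechlorination may take over. The fallback sets out from 4 and comes back at 7, replacing C–N coupling and diazotisation by C–B formation and copper azidation. Miyaura borylation of the C7–Cl bond (B2pin2, XPhos-Pd-G2, KOAc, dioxane, 100 °C) gives the pinacol boronate F10, and copper(II)-mediated azidation (Cu(OAc)2, NaN3, MeOH, air, rt) should give azide 7 directly.

## Further compounds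

F1 | step 5 | 3-iodoimidazo[1,2-a]pyrimidine | Ic1cnc2ncccn12
F2 | step 5 | N-(2,4-dimethoxybenzyl)prop-2-yn-1-amine | C#CCNCc1ccc(OC)cc1OC
F3 | step 5 | N-(2,4-dimethoxybenzyl)-N-(prop-2-yn-1-yl)-1H-pyrrole-2-carboxamide | C#CCN(Cc1ccc(OC)cc1OC)C(=O)c1ccc[nH]1
F4 | step 5 | N-(2,4-dimethoxybenzyl)-N-[3-(imidazo[1,2-a]pyrimidin-3-yl)prop-2-yn-1-yl]-1H-pyrrole-2-carboxamide | COc1ccc(CN(CC#Cc2cnc3ncccn23)C(=O)c2ccc[nH]2)c(OC)c1
F5 | step 5 | 7-(2,4-dimethoxybenzyl)-4-(imidazo[1,2-a]pyrimidin-3-yl)-6,7-dihydropyrrolo[2,3-c]azepin-8(1H)-one | COc1ccc(CN2CC=C(c3cnc4ncccn34)c3cc[nH]c3C2=O)c(OC)c1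
F6 | step 6 | (±)-4-(imidazo[1,2-a]pyrimidin-3-yl)-4,5,6,7-tetrahydropyrrolo[2,3-c]azepin-8(1H)-one | O=C1NCCC(c2cnc3ncccn23)c2cc[nH]c12
F7 | step 6 | (±)-2,3-dibromo-4-(imidazo[1,2-a]pyrimidin-3-yl)-4,5,6,7-tetrahydropyrrolo[2,3-c]azepin-8(1H)-one | O=C1NCCC(c2cnc3ncccn23)c2c(Br)c(Br)[nH]c12
F8 | step 6 | (±)-hymenin | Nc1ncc(C2CCNC(=O)c3[nH]c(Br)c(Br)c32)[nH]1
F9 | step 6 | (±)-5'-bromohymenin | Nc1nc(Br)c(C2CCNC(=O)c3[nH]c(Br)c(Br)c32)[nH]1
F10 | step 3 | 3-[7-(4,4,5,5-tetramethyl-1,3,2-dioxaborolan-2-yl)-1-(p-toluenesulfonyl)-1H-indol-4-yl]imidazo[1,2-a]pyrimidine | Cc1ccc(cc1)S(=O)(=O)n1ccc2c(-c3cnc4ncccn34)ccc(B3OC(C)(C)C(C)(C)O3)c12
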